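The north-west run is this very flask, followed for its first 2.50 min.

| flask | starting material | partner | free catalyst | remark |
|---|---|---|---|---|
| north-west | 2 M | 2 M | 1.8 mM | the very flask that is asked about, followed so far |
| flask | 2.0 M | 2.00 M | 1.8 mM |  |

north-west run (percent of the starting material charged)

| time / min | target / % | starting material / % |
|---|---|---|
| 0.167 | 1.9 | 97.7 |
| 0.500 | 4.3 | 95.6 |
| 0.833 | 6.7 | 93.3 |
| 1.33 | 9.9 | 89.8 |
| 2.00 | 14.4 | 85.0 |
| 2.50 | 18.7 | 81.1 |

(scatter of a reading: 0.5 percentage points)

- steps that have been proposed: catalyst intermediate A -> catalyst intermediate B; catalyst intermediate C <-> free catalyst + target; starting material + free catalyst -> catalyst intermediate A; partner + catalyst intermediate B <-> catalyst intermediate C; 2 partner -> self-condensation product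
- no earlier run changes the charge of free catalyst; that part of a forecast is a guess
- no earlier run changes the charge of partner; that part of a forecast is a guess

1. apparent order in free catalyst when 50% of the starting material are converted (percent change of the rate of making target for one percent more free catalyst charged)
2. apparent order in partner when 50% of the starting material are converted (percent change of the rate of making target for one percent more partner charged)

Two things in that run seemed not to go together. Starting material had fallen to 81.1%, yet target rose along a nearly straight line, at about 0.150 M min⁻¹. That looked like a rate that ignored its reagents.

I reckoned the curve for first order through the last target reading. At 1.33 min it stood at 10.4%, and the reading was 9.9%. The gap of 0.53 percentage points is about one scatter, so the straight line did not tell zero order from first order.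

I defined the gearing as the percent change of the partner left for one percent more partner charged, at a fixed conversion of starting material, with partner going one-for-one with starting material. At half conversion it is 2.00, but at the last reading it was only 1.23. On that one-for-one reckoning, the order asked for is the order in partner left times the gearing. Partner enters a proposed step singly, so I took the order in partner left as near 1 and expected about 2.00. For free catalyst, which cycles, I expected 1.

The forecast gave 1 and 0.3, and said of partner: “I guess a small positive order with wide uncertainty.” My partner figure differed from it.

At 10.4 min, the flask gave 1.6 in free catalyst and 2.2 in partner.

    catalyst intermediate A → catalyst intermediate B (k = 167 s⁻¹)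
    catalyst intermediate C ⇌ free catalyst + target (K = 4.50 M, k = 32.3 s⁻¹)
    starting material + free catalyst → catalyst intermediate A (k = 8.51 M⁻¹ s⁻¹)
    partner + catalyst intermediate B ⇌ catalyst intermediate C (K = 0.280 M⁻¹, k = 1.09 M⁻¹ s⁻¹)
    2 partner → self-condensation product (k = 2.73 × 10⁻⁴ M⁻¹ s⁻¹)

In a run of this flask without the path from 2 partner to self-condensation product, the order in partner was 1.7, which over the gearing of 2.00 gives 0.860 as the order in partner left. With that path in place, the order in partner rose to 2.2 and the order in free catalyst rose from 1.0 to 1.6. Partner was the limiting reagent in this flask, with 4.3% of its charge left against 29% of starting material at 30.0 min.

All runs were generated by integration on assumed constants; noise was put on by code.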